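**Retrosynthetic overview**
1. Hydroazulene numbering is used: C1 carries the isopropyl group and the aroyloxy oxygen, C3a the angular methyl, C5–C6 the epoxide (methyl on C6), C8 the hydroxyl, C8a the ring-fusion hydrogen; β is the face of the C3a methyl.
2. The strategy rests on the seven-membered ring C3a–C4–C5–C6–C7–C8–C8a: with C1 as a ketone and the ring oxygens removed it is a cyclohepta-1,4-diene (C5=C6 and C8=C8a, with C7 between them) fused through C3a–C8a to a cyclopentanone, which is the product of a cis-divinylcyclopropane Cope shift.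
3. Cutting C3a–C4 and joining C6 to C8 leads back to 3-methyl-2-(cis-2-methyl-2-vinylcyclopropyl)cyclopent-2-enone, assembled by Negishi coupling of 2-iodo-3-methylcyclopentenone with an enantiopure cis-iodo(vinyl)cyclopropane (asymmetric Simmons–Smith reaction on a Z-iodoallylic alcohol from propargyl alcohol).
4. After the ring expansion: oxygen at C8 by conjugate borylation/oxidation, isopropyl addition to the C1 ketone, aroylation of the tertiary oxygen, desilylation, hydroxyl-directed epoxidation of C5=C6.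
5. Ring order: cyclopentenone (bought), cyclopropane (step 2), seven-membered ring by three-to-seven ring expansion (step 7), epoxide last (step 15).

Key step: step 7

Remark: the (4R,5R)-dioxaborolane is taken as the ligand enantiomer that gives the (1R,2R)-cyclopropane 4, by extension of its established sense of induction with allylic alcohols; the iodine changes only the CIP priorities, not the face attacked.

**Route**

Step 1
Reactants: 1 prop-2-yn-1-ol
Product: 3 (Z)-3-iodo-2-methylprop-2-en-1-ol, via vinylmagnesium alkoxide 2 (not isolated)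
Conditions: MeMgBr (2.5 equiv), CuI (10 mol%), Et2O, −10 °C to rt; then I2, THF, −40 to 0 °C
Reagents that add atoms: methylmagnesium bromide, C[Mg]Br; iodine, II
Why: Copper-catalysed anti carbomagnesiation of the magnesium propargyl alkoxide puts the methyl on the internal carbon and leaves a vinylmagnesium held cis to the alkoxide, so iodinolysis with retention should give the Z-iodoalkene with iodine and CH2OH on the same side.

Step 2
Reactants: 3 (Z)-3-iodo-2-methylprop-2-en-1-ol
Product: 4 [(1R,2R)-2-iodo-1-methylcyclopropyl]methanol (iodine cis to CH2OH)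
Conditions: Zn(CH2I)2·DME (from Et2Zn, CH2I2, DME), (4R,5R)-2-butyl-N,N,N',N'-tetramethyl-1,3,2-dioxaborolane-4,5-dicarboxamide (1.2 equiv), CH2Cl2, −10 °C to rt; aq NH4Cl, then aq KOH wash
Reagents that add atoms: diiodomethane, ICI
Why: Charette's hydroxyl-directed asymmetric Simmons–Smith cyclopropanation is a stereospecific syn addition (iodine and CH2OH stay cis), and the chiral dioxaborolane bound to the zinc alkoxide selects the alkene face, setting both ring stereocentres.

Step 3
Reactants: 4 [(1R,2R)-2-iodo-1-methylcyclopropyl]methanol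
Product: 5 (1R,2R)-2-iodo-1-methylcyclopropane-1-carbaldehyde
Conditions: Dess–Martin periodinane (1.2 equiv), CH2Cl2, 0 °C to rt; aq NaHCO3/Na2S2O3 wash; solution used directly
Reagents that add atoms: none
Why: Dess–Martin oxidation of a primary alcohol under near-neutral conditions, and since the aldehyde alpha carbon is quaternary neither cyclopropane centre can epimerise.

Step 4
Reactants: 5 (1R,2R)-2-iodo-1-methylcyclopropane-1-carbaldehyde
Product: 6 (1R,2R)-1-ethenyl-2-iodo-1-methylcyclopropane (iodine cis to the ethenyl group)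
Conditions: Ph3PCH3Br, KN(SiMe3)2, Et2O, 0 °C; then 5, 0 °C to rt; volatile product kept as a pentane/Et2O solution
Reagents that add atoms: methyltriphenylphosphonium bromide, [Br-].C[P+](c1ccccc1)(c1ccccc1)c1ccccc1
Why: Wittig methylenation with the non-stabilised ylide turns the aldehyde into the vinyl group without touching the cyclopropyl iodide or the ring stereocentres.

Step 5
Reactants: 7 3-methylcyclopent-2-en-1-one
Product: 8 2-iodo-3-methylcyclopent-2-en-1-one
Conditions: I2 (1.5 equiv), K2CO3, DMAP (20 mol%), THF/H2O 1:1, rt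
Reagents that add atoms: iodine, II
Why: Alpha-iodination of an enone by amine-catalysed conjugate addition, iodination of the resulting enolate and loss of the amine, in the aqueous DMAP variant suited to beta-substituted enones.

Step 6
Reactants: 6 (1R,2R)-1-ethenyl-2-iodo-1-methylcyclopropane; 8 2-iodo-3-methylcyclopent-2-en-1-one
Product: 11 2-[(1R,2R)-2-ethenyl-2-methylcyclopropyl]-3-methylcyclopent-2-en-1-one, via cyclopropyllithium 9 (not isolated), via cyclopropylzinc chloride 10 (not isolated)
Conditions: 6, t-BuLi (2.0 equiv), Et2O, −78 °C; ZnCl2 (THF), −78 to 0 °C; then 8, Pd2(dba)3 (2.5 mol%), SPhos (10 mol%), THF, 0 °C to rt; isolated cold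
Reagents that add atoms: none
Why: Iodine–lithium exchange and transmetalation to zinc proceed with retention because cyclopropyl anions are configurationally stable at −78 °C, and Negishi coupling of the cyclopropylzinc with the alpha-iodoenone (retention at the sp3 carbon) should join the fragments below the temperature at which the product rearranges.

Step 7
Reactants: 11 2-[(1R,2R)-2-ethenyl-2-methylcyclopropyl]-3-methylcyclopent-2-en-1-one
Product: 12 (3aR)-3a,6-dimethyl-3,3a,4,7-tetrahydroazulen-1(2H)-one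
Conditions: PhMe (0.02 M, degassed), silanised sealed tube, 110 °C
Reagents that add atoms: none
Why: Concerted [3,3] sigmatropic shift (cis-divinylcyclopropane Cope rearrangement) through a boat transition state in which the cyclopentenone C=C and the vinyl group both lie over the three-membered ring: the vinyl terminus bonds to the enone beta carbon (new C3a–C4 bond) while the cyclopropane bond between the two substituted carbons (future C8 and C6) breaks, leaving C8=C8a conjugated with the ketone and C5=C6 as the second ring alkene. The closest known reaction type is the thermal rearrangement of cis-2-vinylcyclopropyl-substituted cycloalkenes and enones to fused cyclohepta-1,4-dienes, including cases where a fully substituted alkene terminus becomes a quaternary carbon and heating is needed. The seven-membered ring closes by ring expansion of the cyclopropane (three to seven), its CH2 staying bonded to both former ring carbons as C7, so both ring alkenes are necessarily cis. The only new stereocentre, C3a, is controlled by the two cyclopropane stereocentres: the cis ring ties the vinyl terminus to one face of the cyclopentenone alkene, so the (1R,2R) precursor should give the (3aR) quaternary carbon by chirality transfer while the cyclopropane centres become sp2. The step needs the [3,3] shift to outrun one-centre stereomutation of the cyclopropane, which would erode enantiomeric purity; the cis geometry built in steps 1 to 6, the release of ring strain and the weakened bond at the quaternary cyclopropane carbon secure this, the one brake being the cyclopentenone methyl that must point inward over the ring. No alkyl C–H sits cis to either alkenyl group, so the homodienyl hydrogen shift cannot compete, and base-free, oxygen-free conditions keep the skipped dienone from drifting into conjugation.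

Step 8
Reactants: 12 (3aR)-3a,6-dimethyl-3,3a,4,7-tetrahydroazulen-1(2H)-one
Product: 14 (3aR,8S,8aS)-8-hydroxy-3a,6-dimethyl-3,3a,4,7,8,8a-hexahydroazulen-1(2H)-one, via boryl ketone 13 (not isolated)
Conditions: Cu2O (3 mol%), DPEphos (6 mol%), B2pin2 (1.1 equiv), MeOH (3 equiv), THF, rt (no alkoxide base); then NaBO3·4H2O, THF/H2O, 0 °C to rt
Reagents that add atoms: sodium perborate, [Na+].[Na+].O[B-]1(O)OO[B-](O)(O)OO1
Why: Copper-catalysed conjugate borylation is expected to add the boryl-copper syn across C8=C8a from the face away from the axial C3a methyl (boron on the beta carbon C8), methanol then protonates the copper enolate at C8a on the same face (trans fusion), and perborate oxidises C–B to C–OH with retention, while the absence of alkoxide base leaves the doubly allylic C7 hydrogens alone.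

Step 9
Reactants: 14 (3aR,8S,8aS)-8-hydroxy-3a,6-dimethyl-3,3a,4,7,8,8a-hexahydroazulen-1(2H)-one
Product: 15 (3aR,8S,8aS)-3a,6-dimethyl-8-[(triethylsilyl)oxy]-3,3a,4,7,8,8a-hexahydroazulen-1(2H)-one
Conditions: TESCl, imidazole, CH2Cl2, 0 °C; if a cis-fused epimer is present: DBU (cat.), CH2Cl2, 0 °C
Reagents that add atoms: chlorotriethylsilane, CC[Si](Cl)(CC)CC
Why: Silylation of the secondary alcohol blocks retro-aldol cleavage and later acylation at O8, and because the C8a hydrogen is alpha to the ketone a cis-fused epimer, should one be present, can be equilibrated to the trans-fused ketone with a trace of amine base at this stage.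

Step 10
Reactants: 16 4-hydroxybenzoic acid
Product: 18 4-[(tert-butyldimethylsilyl)oxy]benzoic acid, via bis-silyl ester 17 (not isolated)
Conditions: TBSCl (2.3 equiv), imidazole, DMF, rt; then AcOH/THF/H2O 3:1:1, rt
Reagents that add atoms: tert-butyldimethylsilyl chloride, CC(C)(C)[Si](C)(C)Cl
Why: Silylation of both the phenol and the acid followed by selective hydrolysis of the far more labile silyl ester under mild aqueous acid leaves the aryl silyl ether in place.

Step 11
Reactants: 18 4-[(tert-butyldimethylsilyl)oxy]benzoic acid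
Product: 19 4-[(tert-butyldimethylsilyl)oxy]benzoyl chloride
Conditions: 1-chloro-N,N,2-trimethylprop-1-en-1-amine (1.2 equiv), CH2Cl2, 0 °C to rt; used crude
Reagents that add atoms: 1-chloro-N,N,2-trimethylprop-1-en-1-amine, CC(C)=C(Cl)N(C)C
Why: Ghosez's chloroenamine converts the acid into the acid chloride without releasing HCl, so the aryl silyl ether survives.

Step 12
Reactants: 15 (3aR,8S,8aS)-3a,6-dimethyl-8-[(triethylsilyl)oxy]-3,3a,4,7,8,8a-hexahydroazulen-1(2H)-one
Product: 20 (1R,3aR,8S,8aS)-3a,6-dimethyl-1-(propan-2-yl)-8-[(triethylsilyl)oxy]-1,2,3,3a,4,7,8,8a-octahydroazulen-1-ol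
Conditions: i-PrLi, CeCl3 (dried), THF, −78 °C, 1 h; then 15, −78 °C; aq NH4Cl
Reagents that add atoms: isopropyllithium, [Li]C(C)C
Why: Organocerium 1,2-addition (Imamoto conditions) suppresses enolisation and beta-elimination of the beta-silyloxy ketone, and the nucleophile should attack C1 from the face of the C8a hydrogen, opposite the angular methyl standing 1,3 to the carbonyl across the five-membered ring, placing isopropyl alpha and oxygen beta (1R).

Step 13
Reactants: 20 (1R,3aR,8S,8aS)-3a,6-dimethyl-1-(propan-2-yl)-8-[(triethylsilyl)oxy]-1,2,3,3a,4,7,8,8a-octahydroazulen-1-ol; 19 4-[(tert-butyldimethylsilyl)oxy]benzoyl chloride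
Product: 22 (1R,3aR,8S,8aS)-3a,6-dimethyl-1-(propan-2-yl)-8-[(triethylsilyl)oxy]-1,2,3,3a,4,7,8,8a-octahydroazulen-1-yl 4-[(tert-butyldimethylsilyl)oxy]benzoate, via lithium alkoxide 21 (not isolated)
Conditions: n-BuLi (1.05 equiv), THF, −78 °C; then 19 (1.5 equiv), −78 to 0 °C
Reagents that add atoms: none
Why: O-Acylation of a pre-formed lithium tertiary alkoxide by an aroyl chloride (nucleophilic acyl substitution), run cold with lithium as counter-ion so that the silyl group has little chance to migrate from O8, and no stereocentre is touched.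

Step 14
Reactants: 22 (1R,3aR,8S,8aS)-3a,6-dimethyl-1-(propan-2-yl)-8-[(triethylsilyl)oxy]-1,2,3,3a,4,7,8,8a-octahydroazulen-1-yl 4-[(tert-butyldimethylsilyl)oxy]benzoate
Product: 23 (1R,3aR,8S,8aS)-8-hydroxy-3a,6-dimethyl-1-(propan-2-yl)-1,2,3,3a,4,7,8,8a-octahydroazulen-1-yl 4-hydroxybenzoate
Conditions: HF·pyridine, pyridine, THF, 0 °C to rt
Reagents that add atoms: none
Why: Fluoride cleavage of both silyl ethers under buffered acidic conditions forms no alkoxide, so the aroyl group should stay on the tertiary oxygen instead of migrating to O8.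

Step 15
Reactants: 23 (1R,3aR,8S,8aS)-8-hydroxy-3a,6-dimethyl-1-(propan-2-yl)-1,2,3,3a,4,7,8,8a-octahydroazulen-1-yl 4-hydroxybenzoate
Product: 24 (1R,3aR,5S,6R,8S,8aS)-5,6-epoxy-8-hydroxy-3a,6-dimethyl-1-(propan-2-yl)decahydroazulen-1-yl 4-hydroxybenzoate (CNP0264773.1)
Conditions: VO(acac)2 (5 mol%), t-BuOOH (1.5 equiv, decane), CH2Cl2, 0 °C to rt
Reagents that add atoms: tert-butyl hydroperoxide, CC(C)(C)OO
Why: Vanadium-catalysed hydroxyl-directed epoxidation, in which the C8 hydroxyl (homoallylic to the trisubstituted C5=C6 alkene) binds the vanadium alkylperoxide and delivers oxygen to its own alpha face, also the face away from the angular methyl, setting C5 (S) and C6 (R).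

**Compound list**
1 | prop-2-yn-1-ol (propargyl alcohol) | C#CCO | starting material
2 | bromomagnesium (Z)-3-(bromomagnesio)-2-methylprop-2-en-1-olate | Br[Mg]OC/C(C)=C\[Mg]Br | intermediate (not isolated)
3 | (Z)-3-iodo-2-methylprop-2-en-1-ol | OC/C(C)=C\I | intermediate
4 | [(1R,2R)-2-iodo-1-methylcyclopropyl]methanol | I[C@@H]1C[C@]1(C)CO | intermediate
5 | (1R,2R)-2-iodo-1-methylcyclopropane-1-carbaldehyde | I[C@@H]1C[C@]1(C)C=O | intermediate
6 | (1R,2R)-1-ethenyl-2-iodo-1-methylcyclopropane | I[C@@H]1C[C@]1(C)C=C | intermediate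
7 | 3-methylcyclopent-2-en-1-one | CC1=CC(=O)CC1 | starting material
8 | 2-iodo-3-methylcyclopent-2-en-1-one | CC1=C(I)C(=O)CC1 | intermediate
9 | [(1R,2S)-2-ethenyl-2-methylcyclopropyl]lithium (lithium cis to ethenyl, configuration of 6 retained) | [Li][C@@H]1C[C@]1(C)C=C | intermediate (not isolated)
10 | chloro[(1R,2R)-2-ethenyl-2-methylcyclopropyl]zinc (zinc cis to ethenyl) | Cl[Zn][C@@H]1C[C@]1(C)C=C | intermediate (not isolated)
11 | 2-[(1R,2R)-2-ethenyl-2-methylcyclopropyl]-3-methylcyclopent-2-en-1-one (ethenyl cis to the cyclopentenyl group) | CC1=C([C@@H]2C[C@]2(C)C=C)C(=O)CC1 | intermediate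
12 | (3aR)-3a,6-dimethyl-3,3a,4,7-tetrahydroazulen-1(2H)-one | O=C1CC[C@]2(C)CC=C(C)CC=C21 | intermediate
13 | (3aR,8S,8aR)-3a,6-dimethyl-8-(4,4,5,5-tetramethyl-1,3,2-dioxaborolan-2-yl)-3,3a,4,7,8,8a-hexahydroazulen-1(2H)-one | O=C1CC[C@]2(C)CC=C(C)C[C@H](B3OC(C)(C)C(C)(C)O3)[C@H]21 | intermediate (not isolated)
14 | (3aR,8S,8aS)-8-hydroxy-3a,6-dimethyl-3,3a,4,7,8,8a-hexahydroazulen-1(2H)-one | O=C1CC[C@]2(C)CC=C(C)C[C@H](O)[C@H]21 | intermediate
15 | (3aR,8S,8aS)-3a,6-dimethyl-8-[(triethylsilyl)oxy]-3,3a,4,7,8,8a-hexahydroazulen-1(2H)-one | O=C1CC[C@]2(C)CC=C(C)C[C@H](O[Si](CC)(CC)CC)[C@H]21 | intermediate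
16 | 4-hydroxybenzoic acid | O=C(O)c1ccc(O)cc1 | starting material
17 | tert-butyldimethylsilyl 4-[(tert-butyldimethylsilyl)oxy]benzoate | CC(C)(C)[Si](C)(C)OC(=O)c1ccc(O[Si](C)(C)C(C)(C)C)cc1 | intermediate (not isolated)
18 | 4-[(tert-butyldimethylsilyl)oxy]benzoic acid | CC(C)(C)[Si](C)(C)Oc1ccc(cc1)C(O)=O | intermediate
19 | 4-[(tert-butyldimethylsilyl)oxy]benzoyl chloride | CC(C)(C)[Si](C)(C)Oc1ccc(cc1)C(Cl)=O | intermediate
20 | (1R,3aR,8S,8aS)-3a,6-dimethyl-1-(propan-2-yl)-8-[(triethylsilyl)oxy]-1,2,3,3a,4,7,8,8a-octahydroazulen-1-ol | CC(C)[C@]1(O)CC[C@]2(C)CC=C(C)C[C@H](O[Si](CC)(CC)CC)[C@H]21 | intermediate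
21 | lithium (1R,3aR,8S,8aS)-3a,6-dimethyl-1-(propan-2-yl)-8-[(triethylsilyl)oxy]-1,2,3,3a,4,7,8,8a-octahydroazulen-1-olate | CC(C)[C@]1([O-])CC[C@]2(C)CC=C(C)C[C@H](O[Si](CC)(CC)CC)[C@H]21.[Li+] | intermediate (not isolated)
22 | (1R,3aR,8S,8aS)-3a,6-dimethyl-1-(propan-2-yl)-8-[(triethylsilyl)oxy]-1,2,3,3a,4,7,8,8a-octahydroazulen-1-yl 4-[(tert-butyldimethylsilyl)oxy]benzoate | CC(C)[C@]1(OC(=O)c2ccc(O[Si](C)(C)C(C)(C)C)cc2)CC[C@]2(C)CC=C(C)C[C@H](O[Si](CC)(CC)CC)[C@H]21 | intermediate
23 | (1R,3aR,8S,8aS)-8-hydroxy-3a,6-dimethyl-1-(propan-2-yl)-1,2,3,3a,4,7,8,8a-octahydroazulen-1-yl 4-hydroxybenzoate | CC(C)[C@]1(OC(=O)c2ccc(O)cc2)CC[C@]2(C)CC=C(C)C[C@H](O)[C@H]21 | intermediate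
24 | (1R,3aR,5S,6R,8S,8aS)-5,6-epoxy-8-hydroxy-3a,6-dimethyl-1-(propan-2-yl)decahydroazulen-1-yl 4-hydroxybenzoate (CNP0264773.1) | CC(C)[C@]1(OC(=O)c2ccc(O)cc2)CC[C@]2(C)C[C@@H]3O[C@]3(C)C[C@H](O)[C@H]21 | target

**Step count and risks**

Total step count: 15 steps. Longest linear sequence: 12 steps (steps 1, 2, 3, 4, 6, 7, 8, 9, 12, 13, 14, 15, from propargyl alcohol).

Steps most likely to fail:

1. Step 8. The risk is poor or reversed facial selectivity in the boryl addition: the folded cycloheptadiene puts the C5=C6 bridge under the alpha face of C8, so boron may be delivered to the face that carries the angular methyl. The fallback makes the C8 configuration independent of this step. It sets out from 12 and comes back at 20. Step 8 is run on 12 whatever its facial outcome, giving through the C8-epimeric boryl ketone (3aR,8R,8aR)-3a,6-dimethyl-8-(4,4,5,5-tetramethyl-1,3,2-dioxaborolan-2-yl)-3,3a,4,7,8,8a-hexahydroazulen-1(2H)-one F1 the C8-epimeric hydroxy ketone (3aR,8R,8aS)-8-hydroxy-3a,6-dimethyl-3,3a,4,7,8,8a-hexahydroazulen-1(2H)-one F2; any 14 formed alongside follows the same path and converges later. TESCl/imidazole gives the silyl ether (3aR,8R,8aS)-3a,6-dimethyl-8-[(triethylsilyl)oxy]-3,3a,4,7,8,8a-hexahydroazulen-1(2H)-one F3, and i-PrLi/CeCl3 gives the tertiary alcohol (1R,3aR,8R,8aS)-3a,6-dimethyl-1-(propan-2-yl)-8-[(triethylsilyl)oxy]-1,2,3,3a,4,7,8,8a-octahydroazulen-1-ol F4. PPTS in MeOH removes the silyl group to give the diol (1R,3aR,8R,8aS)-3a,6-dimethyl-1-(propan-2-yl)-1,2,3,3a,4,7,8,8a-octahydroazulene-1,8-diol F5, and Dess–Martin periodinane oxidises its secondary alcohol to (1R,3aR,8aR)-1-hydroxy-3a,6-dimethyl-1-(propan-2-yl)-2,3,3a,4,7,8a-hexahydroazulen-8(1H)-one F6, in which the C8 stereocentre is erased. Me4NBH(OAc)3 in MeCN/AcOH at −30 °C (hydroxyl-directed, anti-selective 1,3-reduction) then delivers hydride from boron held on the tertiary hydroxyl, that is to the beta face of C8, giving the 1,8-anti diol (1R,3aR,8S,8aS)-3a,6-dimethyl-1-(propan-2-yl)-1,2,3,3a,4,7,8,8a-octahydroazulene-1,8-diol F7. TESCl/imidazole silylates only the secondary hydroxyl, and the route is rejoined at 20.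

2. Step 7. The risk is a sluggish ring expansion at the fully substituted enone terminus, so that the temperature needed allows one-centre stereomutation of the cyclopropane (loss of enantiomeric purity) or hydrogen shifts in the product. The fallback replaces the thermal pericyclic shift by a charge-accelerated, stepwise ring expansion at low temperature. It sets out from 11 and comes back at 12. Complexing the enone carbonyl of 11 with Me2AlCl in CH2Cl2 at −78 to 0 °C makes the beta carbon electrophilic; the tethered vinyl group attacks it on the face fixed by the cis cyclopropane, and the cyclopropylcarbinyl cation so formed opens toward the aluminium enolate to give 12. Acid acceleration of the Cope rearrangement is established for 2-acyl-1,5-dienes, of which 11 is one. No new compound is made on this path (F0).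

3. Step 13. The risk is slow acylation of the crowded tertiary alkoxide, which gives time for the triethylsilyl group to migrate from O8 to O1 and for the aroyl group to end on the wrong oxygen. The fallback uses an ether at O8 that cannot migrate. It sets out from 14 and comes back at 23. 4-Methoxybenzyl trichloroacetimidate with catalytic La(OTf)3 in toluene gives the ether (3aR,8S,8aS)-8-[(4-methoxybenzyl)oxy]-3a,6-dimethyl-3,3a,4,7,8,8a-hexahydroazulen-1(2H)-one F8. i-PrLi/CeCl3 gives the tertiary alcohol (1R,3aR,8S,8aS)-8-[(4-methoxybenzyl)oxy]-3a,6-dimethyl-1-(propan-2-yl)-1,2,3,3a,4,7,8,8a-octahydroazulen-1-ol F9. n-BuLi followed by 19 gives the ester (1R,3aR,8S,8aS)-8-[(4-methoxybenzyl)oxy]-3a,6-dimethyl-1-(propan-2-yl)-1,2,3,3a,4,7,8,8a-octahydroazulen-1-yl 4-[(tert-butyldimethylsilyl)oxy]benzoate F10. DDQ in CH2Cl2/pH 7 buffer removes the benzyl ether to give (1R,3aR,8S,8aS)-8-hydroxy-3a,6-dimethyl-1-(propan-2-yl)-1,2,3,3a,4,7,8,8a-octahydroazulen-1-yl 4-[(tert-butyldimethylsilyl)oxy]benzoate F11, and HF·pyridine/pyridine frees the phenol, rejoining the route at 23.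

Further compounds
F1 | step 8 | (3aR,8R,8aR)-3a,6-dimethyl-8-(4,4,5,5-tetramethyl-1,3,2-dioxaborolan-2-yl)-3,3a,4,7,8,8a-hexahydroazulen-1(2H)-one | O=C1CC[C@]2(C)CC=C(C)C[C@@H](B3OC(C)(C)C(C)(C)O3)[C@H]21
F2 | step 8 | (3aR,8R,8aS)-8-hydroxy-3a,6-dimethyl-3,3a,4,7,8,8a-hexahydroazulen-1(2H)-one | O=C1CC[C@]2(C)CC=C(C)C[C@@H](O)[C@H]21
F3 | step 8 | (3aR,8R,8aS)-3a,6-dimethyl-8-[(triethylsilyl)oxy]-3,3a,4,7,8,8a-hexahydroazulen-1(2H)-one | O=C1CC[C@]2(C)CC=C(C)C[C@@H](O[Si](CC)(CC)CC)[C@H]21
F4 | step 8 | (1R,3aR,8R,8aS)-3a,6-dimethyl-1-(propan-2-yl)-8-[(triethylsilyl)oxy]-1,2,3,3a,4,7,8,8a-octahydroazulen-1-ol | CC(C)[C@]1(O)CC[C@]2(C)CC=C(C)C[C@@H](O[Si](CC)(CC)CC)[C@H]21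
F5 | step 8 | (1R,3aR,8R,8aS)-3a,6-dimethyl-1-(propan-2-yl)-1,2,3,3a,4,7,8,8a-octahydroazulene-1,8-diol | CC(C)[C@]1(O)CC[C@]2(C)CC=C(C)C[C@@H](O)[C@H]21
F6 | step 8 | (1R,3aR,8aR)-1-hydroxy-3a,6-dimethyl-1-(propan-2-yl)-2,3,3a,4,7,8a-hexahydroazulen-8(1H)-one | CC(C)[C@]1(O)CC[C@]2(C)CC=C(C)CC(=O)[C@H]21
F7 | step 8 | (1R,3aR,8S,8aS)-3a,6-dimethyl-1-(propan-2-yl)-1,2,3,3a,4,7,8,8a-octahydroazulene-1,8-diol | CC(C)[C@]1(O)CC[C@]2(C)CC=C(C)C[C@H](O)[C@H]21
F0 | step 7 | none | none
F8 | step 13 | (3aR,8S,8aS)-8-[(4-methoxybenzyl)oxy]-3a,6-dimethyl-3,3a,4,7,8,8a-hexahydroazulen-1(2H)-one | O=C1CC[C@]2(C)CC=C(C)C[C@H](OCc3ccc(OC)cc3)[C@H]21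
F9 | step 13 | (1R,3aR,8S,8aS)-8-[(4-methoxybenzyl)oxy]-3a,6-dimethyl-1-(propan-2-yl)-1,2,3,3a,4,7,8,8a-octahydroazulen-1-ol | CC(C)[C@]1(O)CC[C@]2(C)CC=C(C)C[C@H](OCc3ccc(OC)cc3)[C@H]21
F10 | step 13 | (1R,3aR,8S,8aS)-8-[(4-methoxybenzyl)oxy]-3a,6-dimethyl-1-(propan-2-yl)-1,2,3,3a,4,7,8,8a-octahydroazulen-1-yl 4-[(tert-butyldimethylsilyl)oxy]benzoate | CC(C)[C@]1(OC(=O)c2ccc(O[Si](C)(C)C(C)(C)C)cc2)CC[C@]2(C)CC=C(C)C[C@H](OCc3ccc(OC)cc3)[C@H]21
F11 | step 13 | (1R,3aR,8S,8aS)-8-hydroxy-3a,6-dimethyl-1-(propan-2-yl)-1,2,3,3a,4,7,8,8a-octahydroazulen-1-yl 4-[(tert-butyldimethylsilyl)oxy]benzoate | CC(C)[C@]1(OC(=O)c2ccc(O[Si](C)(C)C(C)(C)C)cc2)CC[C@]2(C)CC=C(C)C[C@H](O)[C@H]21
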